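**Strategy.** The route rests on taking ring C of the upper flavan apart across C4a–C4 and C2–C3. Its C3–C4 unit becomes an (E)-alkenyl boronate on C2′ of the lower pyrogallol ring, and ring A, O1 and C2 become an O-aryl oxocarbenium ion. Their cationic [4+2] union (oxa-Povarov type) forms both bonds and the three stereocentres C2, C3 and C4 in one operation. It exploits the 3′- and 5′-oxygens ortho and para to C2′, which stabilise a cation at C4, and C4a, which lies para to the 7-oxygen of ring A. The lower unit comes from (+)-dihydrorobinetin and stays a C4 ketone until the last step; boron at C3 is later oxidised to the hydroxyl.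

Key step: step 7

Assumption and numbering: (+)-(2R,3R)-dihydrorobinetin is taken as a purchasable chiral-pool material; flavan numbering is used, "lower unit" means the flavan that ends as the 3,4-diol, and primes mark its pyrogallol ring.

**Step 1**
Reactants: 1 (+)-dihydrorobinetin; 2 benzyl bromide
Product: 3 tetra-O-benzyl dihydrorobinetin with free 3-OH
Conditions: BnBr (4.4 equiv), K2CO3, DMF, rt, Ar
Reagents that add atoms: benzyl bromide, BrCc1ccccc1
Why: Williamson ether synthesis: K2CO3 deprotonates only the four phenols, which are benzylated, while the less acidic secondary 3-OH stays free and the mild base at room temperature leaves C2 and C3 of the flavanone untouched.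

**Step 2**
Reactants: 3 tetra-O-benzyl dihydrorobinetin; 4 benzyl chloroformate
Product: 5 3-O-benzyloxycarbonyl tetra-O-benzyl dihydrorobinetin
Conditions: CbzCl, pyridine, DMAP (cat.), CH2Cl2, 0 °C to rt
Reagents that add atoms: benzyl chloroformate, O=C(Cl)OCc1ccccc1
Why: DMAP-catalysed O-acylation with a chloroformate gives the benzyl carbonate, which keeps the 3-OH from trapping cations in step 7 and is removed in the hydrogenolysis of step 9.

**Step 3**
Reactants: 5 carbonate; 6 N-bromosuccinimide
Product: 7 2′-bromide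
Conditions: NBS (1.05 equiv), MeCN, 0 °C to rt, dark
Reagents that add atoms: N-bromosuccinimide, O=C1CCC(=O)N1Br
Why: Electrophilic aromatic bromination should go to C2′ (equivalent to C6′) of the tris(benzyloxy)phenyl ring, ortho and para to two benzyloxy groups, because ring A is deactivated by the C4 carbonyl and the first bromine slows a second substitution.

**Step 4**
Reactants: 7 2′-bromide; 8 vinylboronic acid pinacol ester
Product: 9 (E)-alkenyl boronate of the lower unit
Conditions: Pd(P(t-Bu)3)2 (cat.), Cy2NMe, toluene, 80 °C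
Reagents that add atoms: vinylboronic acid pinacol ester, C=CB1OC(C)(C)C(C)(C)O1
Why: Mizoroki–Heck reaction: syn-carbopalladation of the vinyl boronate and syn-β-hydride elimination should give the (E)-alkenyl boronate, and the water-free amine base disfavours transmetalation of boron (the Suzuki–Miyaura pathway).

**Step 5**
Reactants: 10 3,4,5-tris(benzyloxy)benzaldehyde; 11 trimethyl orthoformate
Product: 12 dimethyl acetal
Conditions: HC(OMe)3, p-TsOH·H2O (cat.), MeOH, rt
Reagents that add atoms: trimethyl orthoformate, COC(OC)OC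
Why: Acid-catalysed acetalisation, driven by trimethyl orthoformate as the dehydrating agent.

**Step 6**
Reactants: 12 dimethyl acetal; 13 acetyl chloride; 14 3-(benzyloxy)phenol
Product: 16 mixed aryl methyl acetal, via α-chlorobenzyl methyl ether 15 (not isolated)
Conditions: AcCl, SOCl2 (cat.), CH2Cl2, rt; evaporate; then 14, i-Pr2NEt, CH2Cl2, 0 °C to rt
Reagents that add atoms: 3-(benzyloxy)phenol, Oc1cccc(OCc2ccccc2)c1
Why: Acetyl chloride exchanges one methoxy group for chloride via the oxocarbenium ion (α-chloro ether formation), and the phenol then displaces chloride in an SN1-type O-alkylation under amine base to give the racemic mixed acetal, whose stereocentre is lost on ionisation in step 7.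

**Step 7**
Reactants: 9 (E)-alkenyl boronate; 16 mixed aryl methyl acetal
Product: 19 3-boryl-4-arylflavan cycloadduct, via aryloxycarbenium ion 17 (not isolated), via benzylic cation 18 (not isolated)
Conditions: SnCl4 (2.5 equiv), CH2Cl2, −78 °C; then aq. NaHCO3
Reagents that add atoms: none
Why: Proposed new method: SnCl4 ionises the methoxy group of 16 to the O-aryl oxocarbenium ion 17, whose C2 is attacked by the boron-bearing alkene carbon of 9 to give the benzylic cation 18, and C4a of ring A then attacks this cation, so that the two bonds arise in a stepwise cationic [4+2] process; the closest known reaction type is the SnCl4-promoted oxa-Povarov reaction of mixed aryl alkyl acetals with styrenes, which gives 2,4-cis-chromans, and the new element is the boryl group on the attacked alkene carbon. The 3′- and 5′-benzyloxy groups ortho and para to C2′ stabilise a cation at C4 while the vacant orbital of boron disfavours one at C3, so C3 is the nucleophilic carbon, and boron should stay on C3 because cation 18 lies β to it and is trapped by ring A within the molecule before chloride can attack boron. Ring C closes as a six-membered ring by electrophilic aromatic substitution at C4a (6-exo-trig at the trigonal cation) through a chair-like transition state, at the position para to the 7-benzyloxy group and not at the hindered position between the two oxygens of ring A. For C3 and C4 the E-alkene geometry is carried into the ring, so boron and the lower aryl group end up trans, and at C2 the aryl group takes the equatorial site of the chair, trans to boron and cis to the C4 aryl group, which gives the 2,3-trans-3,4-trans ring. Chemoselectivity is secured by the oxidation level and protection of the lower unit: as a C4 ketone it cannot ionise to a second benzylic cation, and its 3-OH is masked as the carbonate so that it cannot trap cation 18. The sense of this all-trans ring relative to the lower unit depends on which alkene face is attacked, for which the only resident bias is the C2 stereocentre of the lower unit ortho to the alkene, so the diastereomer with the mirror-image upper ring is expected alongside 19 and would be removed by chromatography.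

**Step 8**
Reactants: 19 cycloadduct; 20 sodium perborate tetrahydrate
Product: 21 benzyl-protected 4-arylflavan-3-ol with lower ketone
Conditions: NaBO3·4H2O, THF/H2O (1:1), rt
Reagents that add atoms: sodium perborate, [Na+].[Na+].O[B-]1(O)OO[B-](O)(O)OO1
Why: Oxidation of the C–B bond by peroxoborate: the 1,2-shift of C3 from boron to oxygen proceeds with retention, so the equatorial boryl group becomes the equatorial 3-OH trans to both aryl groups, and the mildly basic medium should spare the flavanone and the carbonate.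

**Step 9**
Reactants: 21 benzyl-protected 4-arylflavan-3-ol
Product: 22 free phenolic dimer with lower C4 ketone
Conditions: H2 (1 atm), Pd(OH)2/C, THF/MeOH, rt
Reagents that add atoms: none
Why: Catalytic hydrogenolysis cleaves the eight O-benzyl bonds and the benzyl carbonate (with loss of CO2), while the electron-rich aryl ketone and the cyclic benzylic C–O bonds should survive under neutral conditions at 1 atm.

**Step 10**
Reactants: 22 free phenolic dimer with lower C4 ketone
Product: 23 target CNP0205451.4
Conditions: NaBH4, MeOH, 0 °C, Ar; then dilute AcOH to pH 6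
Reagents that add atoms: none
Why: Borohydride reduction of the 2,3-trans-dihydroflavonol ketone: hydride should add to the face that gives the equatorial C4 hydroxyl trans to the 3-OH (substrate control by the half-chair with equatorial C2 and C3 substituents), which sets (4R) as in the reduction of dihydroflavonols to 2,3-trans-3,4-trans-flavan-3,4-diols.

**Compound list**

1 | (+)-dihydrorobinetin, (2R,3R)-3,7-dihydroxy-2-(3,4,5-trihydroxyphenyl)chroman-4-one | Oc1cc(cc(O)c1O)[C@H]1Oc2cc(O)ccc2C(=O)[C@@H]1O | starting material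
2 | benzyl bromide | BrCc1ccccc1 | starting material
3 | (2R,3R)-7-(benzyloxy)-3-hydroxy-2-[3,4,5-tris(benzyloxy)phenyl]chroman-4-one | c1(OCc9ccccc9)cc(cc(OCc9ccccc9)c1OCc9ccccc9)[C@H]1Oc2cc(OCc9ccccc9)ccc2C(=O)[C@@H]1O | intermediate
4 | benzyl chloroformate | O=C(Cl)OCc1ccccc1 | starting material
5 | benzyl (2R,3R)-7-(benzyloxy)-4-oxo-2-[3,4,5-tris(benzyloxy)phenyl]chroman-3-yl carbonate | c1(OCc9ccccc9)cc(cc(OCc9ccccc9)c1OCc9ccccc9)[C@H]1Oc2cc(OCc9ccccc9)ccc2C(=O)[C@@H]1OC(=O)OCc9ccccc9 | intermediate
6 | N-bromosuccinimide | O=C1CCC(=O)N1Br | starting material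
7 | benzyl (2R,3R)-7-(benzyloxy)-2-[3,4,5-tris(benzyloxy)-2-bromophenyl]-4-oxochroman-3-yl carbonate | c1(OCc9ccccc9)c(Br)c(cc(OCc9ccccc9)c1OCc9ccccc9)[C@H]1Oc2cc(OCc9ccccc9)ccc2C(=O)[C@@H]1OC(=O)OCc9ccccc9 | intermediate
8 | vinylboronic acid pinacol ester, 2-ethenyl-4,4,5,5-tetramethyl-1,3,2-dioxaborolane | C=CB1OC(C)(C)C(C)(C)O1 | starting material
9 | benzyl (2R,3R)-7-(benzyloxy)-4-oxo-2-{3,4,5-tris(benzyloxy)-2-[(E)-2-(4,4,5,5-tetramethyl-1,3,2-dioxaborolan-2-yl)ethenyl]phenyl}chroman-3-yl carbonate | c1(OCc9ccccc9)c(/C=C/B8OC(C)(C)C(C)(C)O8)c(cc(OCc9ccccc9)c1OCc9ccccc9)[C@H]1Oc2cc(OCc9ccccc9)ccc2C(=O)[C@@H]1OC(=O)OCc9ccccc9 | intermediate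
10 | 3,4,5-tris(benzyloxy)benzaldehyde | O=Cc1cc(OCc2ccccc2)c(OCc2ccccc2)c(OCc2ccccc2)c1 | starting material
11 | trimethyl orthoformate | COC(OC)OC | starting material
12 | 1,2,3-tris(benzyloxy)-5-(dimethoxymethyl)benzene | COC(OC)c1cc(OCc2ccccc2)c(OCc2ccccc2)c(OCc2ccccc2)c1 | intermediate
13 | acetyl chloride | CC(Cl)=O | starting material
14 | 3-(benzyloxy)phenol | Oc1cccc(OCc2ccccc2)c1 | starting material
15 | 1,2,3-tris(benzyloxy)-5-[chloro(methoxy)methyl]benzene (racemic, not isolated) | COC(Cl)c1cc(OCc2ccccc2)c(OCc2ccccc2)c(OCc2ccccc2)c1 | intermediate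
16 | 1,2,3-tris(benzyloxy)-5-{[3-(benzyloxy)phenoxy](methoxy)methyl}benzene (racemic) | COC(Oc1cccc(OCc2ccccc2)c1)c1cc(OCc2ccccc2)c(OCc2ccccc2)c(OCc2ccccc2)c1 | intermediate
17 | [3-(benzyloxy)phenyl]{[3,4,5-tris(benzyloxy)phenyl]methylidene}oxonium (not isolated) | [O+](=Cc1cc(OCc9ccccc9)c(OCc9ccccc9)c(OCc9ccccc9)c1)c1cccc(OCc9ccccc9)c1 | intermediate
18 | open-chain benzylic cation: C4 cationic and bonded to C2′ of the lower unit, C3 carrying the pinacolboryl group, C2 carrying the 3-(benzyloxy)phenoxy and 3,4,5-tris(benzyloxy)phenyl groups, C2 and C3 already in the relative arrangement of 19 (not isolated) | c1(OCc9ccccc9)cccc(c1)O[C@H](c1cc(OCc9ccccc9)c(OCc9ccccc9)c(OCc9ccccc9)c1)[C@@H](B8OC(C)(C)C(C)(C)O8)[CH+]c1c([C@H]2Oc3cc(OCc9ccccc9)ccc3C(=O)[C@@H]2OC(=O)OCc9ccccc9)cc(OCc9ccccc9)c(OCc9ccccc9)c1OCc9ccccc9 | intermediate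
19 | benzyl (2R,3R)-7-(benzyloxy)-2-{3,4,5-tris(benzyloxy)-2-[(2S,3S,4S)-7-(benzyloxy)-3-(4,4,5,5-tetramethyl-1,3,2-dioxaborolan-2-yl)-2-[3,4,5-tris(benzyloxy)phenyl]chroman-4-yl]phenyl}-4-oxochroman-3-yl carbonate (upper ring 2,3-trans-3,4-trans; the 2S label follows from boron at C3) | O(Cc9ccccc9)c1ccc2c(c1)O[C@H](c1cc(OCc9ccccc9)c(OCc9ccccc9)c(OCc9ccccc9)c1)[C@@H](B8OC(C)(C)C(C)(C)O8)[C@@H]2c1c([C@H]2Oc3cc(OCc9ccccc9)ccc3C(=O)[C@@H]2OC(=O)OCc9ccccc9)cc(OCc9ccccc9)c(OCc9ccccc9)c1OCc9ccccc9 | intermediate
20 | sodium perborate tetrahydrate (NaBO3·4H2O; SMILES of the anhydrous peroxoborate salt) | [Na+].[Na+].O[B-]1(O)OO[B-](O)(O)OO1 | starting material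
21 | benzyl (2R,3R)-7-(benzyloxy)-2-{3,4,5-tris(benzyloxy)-2-[(2R,3S,4S)-7-(benzyloxy)-3-hydroxy-2-[3,4,5-tris(benzyloxy)phenyl]chroman-4-yl]phenyl}-4-oxochroman-3-yl carbonate | O(Cc9ccccc9)c1ccc2c(c1)O[C@H](c1cc(OCc9ccccc9)c(OCc9ccccc9)c(OCc9ccccc9)c1)[C@@H](O)[C@@H]2c1c([C@H]2Oc3cc(OCc9ccccc9)ccc3C(=O)[C@@H]2OC(=O)OCc9ccccc9)cc(OCc9ccccc9)c(OCc9ccccc9)c1OCc9ccccc9 | intermediate
22 | (2R,3R)-3,7-dihydroxy-2-{3,4,5-trihydroxy-2-[(2R,3S,4S)-3,7-dihydroxy-2-(3,4,5-trihydroxyphenyl)chroman-4-yl]phenyl}chroman-4-one | Oc1ccc2c(c1)O[C@H](c1cc(O)c(O)c(O)c1)[C@@H](O)[C@@H]2c1c([C@H]2Oc3cc(O)ccc3C(=O)[C@@H]2O)cc(O)c(O)c1O | intermediate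
23 | CNP0205451.4, (2R,3S,4R)-2-{3,4,5-trihydroxy-2-[(2R,3S,4S)-3,7-dihydroxy-2-(3,4,5-trihydroxyphenyl)chroman-4-yl]phenyl}chroman-3,4,7-triol | Oc1ccc2c(c1)O[C@H](c1cc(O)c(O)c(O)c1)[C@@H](O)[C@@H]2c1c([C@H]2Oc3cc(O)ccc3[C@@H](O)[C@@H]2O)cc(O)c(O)c1O | target

**Step count and risks**

Total steps: 10. Longest linear sequence: 8 steps (steps 1, 2, 3, 4, 7, 8, 9, 10); steps 5 and 6 form the second branch.

Steps most likely to fail:

1. Step 7 (bears the label "Proposed new method:"). What may go wrong: loss of boron from cation 18 by deborylative elimination before ring A closes, attack of the oxocarbenium ion on an arene instead of the alkene, and lack of discrimination between the two alkene faces, which would waste the share of material that goes to the diastereomer with the mirror-image upper ring. Fallback by known chemistry, setting out from 3: NaBH4 in EtOH/THF at 0 °C reduces the ketone to (2R,3S,4R)-7-(benzyloxy)-2-[3,4,5-tris(benzyloxy)phenyl]chroman-3,4-diol F1. Its C4 hydroxyl is then ionised with BF3·OEt2 in CH2Cl2 at −40 °C in the presence of an excess of 5. The tris(benzyloxy)phenyl ring of 5 attacks the flavan-4-yl cation at C2′, anti to the 3-OH (the standard Friedel–Crafts interflavan coupling of a flavan-3,4-diol). Here C2 and C3 of the upper unit come from the chiral pool and C4 is set by the anti attack. The fallback comes back to the route at 21.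

2. Step 4. What may go wrong: slow oxidative addition of zerovalent palladium into the hindered, electron-rich C–Br bond, transmetalation of the vinyl boronate in place of insertion (which would give the boron-free styrene), and base-induced epimerisation of the flavanone at 80 °C. Fallback, setting out from 7: Sonogashira coupling with trimethylsilylacetylene (PdCl2(PPh3)2, CuI, Et3N, THF, 50 °C) gives benzyl (2R,3R)-7-(benzyloxy)-4-oxo-2-{3,4,5-tris(benzyloxy)-2-[(trimethylsilyl)ethynyl]phenyl}chroman-3-yl carbonate F2. Desilylation with TBAF buffered by AcOH in THF at 0 °C gives the terminal alkyne benzyl (2R,3R)-7-(benzyloxy)-2-[3,4,5-tris(benzyloxy)-2-ethynylphenyl]-4-oxochroman-3-yl carbonate F3. Syn-hydroboration with pinacolborane and catalytic Cp2Zr(H)Cl in CH2Cl2 then places boron at the terminal carbon with E geometry. The fallback comes back to the route at 9.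

3. Step 3. What may go wrong: bromination on ring A (C6) instead of the pyrogallol ring, or a second bromination at C6′. Fallback, setting out from 5: Vilsmeier–Haack formylation (POCl3, DMF, 0 to 60 °C, then aq. NaOAc) uses a weaker electrophile that should attack only the most electron-rich ring and stop after one substitution, giving benzyl (2R,3R)-7-(benzyloxy)-2-[3,4,5-tris(benzyloxy)-2-formylphenyl]-4-oxochroman-3-yl carbonate F4. Takai-type olefination of the aldehyde with 2-(dichloromethyl)-4,4,5,5-tetramethyl-1,3,2-dioxaborolane, CrCl2 and LiI in THF at rt then gives the (E)-alkenyl boronate. The fallback comes back to the route at 9 and bypasses 7.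

**Further compounds**

F1 | step 7 | (2R,3S,4R)-7-(benzyloxy)-2-[3,4,5-tris(benzyloxy)phenyl]chroman-3,4-diol | c1(OCc9ccccc9)cc(cc(OCc9ccccc9)c1OCc9ccccc9)[C@H]1Oc2cc(OCc9ccccc9)ccc2[C@@H](O)[C@@H]1O
F2 | step 4 | benzyl (2R,3R)-7-(benzyloxy)-4-oxo-2-{3,4,5-tris(benzyloxy)-2-[(trimethylsilyl)ethynyl]phenyl}chroman-3-yl carbonate | c1(OCc9ccccc9)c(C#C[Si](C)(C)C)c(cc(OCc9ccccc9)c1OCc9ccccc9)[C@H]1Oc2cc(OCc9ccccc9)ccc2C(=O)[C@@H]1OC(=O)OCc9ccccc9
F3 | step 4 | benzyl (2R,3R)-7-(benzyloxy)-2-[3,4,5-tris(benzyloxy)-2-ethynylphenyl]-4-oxochroman-3-yl carbonate | c1(OCc9ccccc9)c(C#C)c(cc(OCc9ccccc9)c1OCc9ccccc9)[C@H]1Oc2cc(OCc9ccccc9)ccc2C(=O)[C@@H]1OC(=O)OCc9ccccc9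
F4 | step 3 | benzyl (2R,3R)-7-(benzyloxy)-2-[3,4,5-tris(benzyloxy)-2-formylphenyl]-4-oxochroman-3-yl carbonate | c1(OCc9ccccc9)c(C=O)c(cc(OCc9ccccc9)c1OCc9ccccc9)[C@H]1Oc2cc(OCc9ccccc9)ccc2C(=O)[C@@H]1OC(=O)OCc9ccccc9
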